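**Retrosynthetic overview**
- The only ring is closed late: C2=C3 by ring-closing metathesis of an acyclic octa-1,7-diene, followed by MOM removal.
- C1–C2: vinyl Grignard addition to a β-hydroxy ketone; the magnesium chelate sets C1.
- C4–C5: an α-alkoxyallyl carbanion equivalent, (Z)-γ-(MOM-oxy)allyl-Ipc2-borane, adds through its oxygen-bearing carbon to the C5 aldehyde and sets C4 and C5 together.
- C1–C6 and C1–C1′: 1,3-dithiane serves as the C1 acyl-anion linchpin, alkylated first with BrCH2CH(OMe)2 and then with the C17 bromide.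
- Side chain: the (E)-olefin comes from a B-alkyl Suzuki coupling of 11-bromoundec-1-ene/9-BBN with (E)-1-iodohex-1-ene, made from 1-hexyne.

Assumption: the target is the (1R,4R,5R)-triol encoded by the SMILES (1-OH cis to 4-OH, 4-OH trans to 5-OH); reagents that put no carbon into the target (DIBAL-H, 9-BBN, (−)-Ipc2BOMe, Grubbs II and the like) are bought.

**Step 1**
Reactants: 1 hex-1-yne
Product: 3 (E)-1-iodohex-1-ene, via (E)-hex-1-enyl(diisobutyl)alane 2 (not isolated)
Conditions: DIBAL-H, hexane, 50 °C; then I2, THF, −50 °C → rt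
Reagents that add atoms: iodine, II
Why: Zweifel hydroalumination–iodinolysis: syn addition of Al–H puts aluminium on C1 trans to the butyl group, and I2 cleaves the C–Al bond with retention, so only the (E)-iodide forms.

**Step 2**
Reactants: 4 11-bromoundec-1-ene; 3 (E)-1-iodohex-1-ene
Product: 6 (E)-1-bromoheptadec-12-ene, via B-(11-bromoundecyl)-9-BBN 5 (not isolated)
Conditions: 9-BBN, THF, 0 °C → rt; then 3, PdCl2(dppf) (3 mol %), K3PO4 (aq), DMF, rt
Reagents that add atoms: none
Why: B-alkyl Suzuki–Miyaura coupling: 9-BBN hydroborates only the terminal alkene (anti-Markovnikov), the vinyl iodide couples at room temperature with retention of the E geometry, and the unactivated primary C–Br bond is inert to Pd(dppf).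

**Step 3**
Reactants: 7 1,3-dithiane; 8 2-bromo-1,1-dimethoxyethane
Product: 10 2-(2,2-dimethoxyethyl)-1,3-dithiane, via 2-lithio-1,3-dithiane 9 (not isolated)
Conditions: n-BuLi, THF, −30 °C; then 8, −78 °C → rt
Reagents that add atoms: none
Why: Corey–Seebach alkylation: the lithiated dithiane (a carbonyl carbon used as a nucleophile) displaces the primary bromide by SN2 and forms C1–C6; no stereocentre is made.

**Step 4**
Reactants: 10 2-(2,2-dimethoxyethyl)-1,3-dithiane; 6 (E)-1-bromoheptadec-12-ene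
Product: 13 2-{2-[(E)-heptadec-12-en-1-yl]-1,3-dithian-2-yl}acetaldehyde, via lithiated dithiane acetal 11 (not isolated), via dimethyl acetal 12 (not isolated)
Conditions: n-BuLi, THF, −20 °C; 6, DMPU, −78 °C → rt; then 2 M HCl, THF, rt
Reagents that add atoms: water, O
Why: Second Corey–Seebach alkylation of the same carbon (the C1 acyl-anion equivalent) with the primary C17 bromide forms C1–C1′, and aqueous acid then hydrolyses only the dimethyl acetal because the dithiane is acid-stable; no stereocentre is made.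

**Step 5**
Reactants: 14 prop-2-en-1-ol (allyl alcohol)
Product: 15 3-(methoxymethoxy)prop-1-ene (allyl MOM ether)
Conditions: MOMCl, i-Pr2NEt, CH2Cl2, 0 °C → rt
Reagents that add atoms: chloromethyl methyl ether, COCCl
Why: Williamson-type O-alkylation (MOM protection) of a primary alcohol gives the ether whose O–CH2 position is lithiated in step 6.

**Step 6**
Reactants: 13 2-{2-[(E)-heptadec-12-en-1-yl]-1,3-dithian-2-yl}acetaldehyde; 15 3-(methoxymethoxy)prop-1-ene
Product: 17 (2R,3R)-1-{2-[(E)-heptadec-12-en-1-yl]-1,3-dithian-2-yl}-3-(methoxymethoxy)pent-4-en-2-ol, via (Z)-γ-(methoxymethoxy)allyl-Ipc2-borane 16 (not isolated)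
Conditions: 15, s-BuLi, THF, −78 °C; (−)-Ipc2BOMe; BF3·OEt2; 13, −78 °C; then HOCH2CH2NH2, rt
Reagents that add atoms: none
Why: Brown asymmetric (Z)-γ-alkoxyallylboration: the oxygen-bearing allyl carbon, made nucleophilic by α-lithiation and trapping on boron (an α-alkoxy carbanion equivalent), adds to the aldehyde carbon through a closed chair transition state, so the Z geometry gives the syn relationship and the Ipc groups from (+)-α-pinene direct attack to the Si face, setting C4 and C5 as (R,R) (typically ≥98% de and about 90–95% ee); ethanolamine work-up avoids sulfur oxidation.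

**Step 7**
Reactants: 17 (2R,3R)-1-{2-[(E)-heptadec-12-en-1-yl]-1,3-dithian-2-yl}-3-(methoxymethoxy)pent-4-en-2-ol
Product: 18 (3R,4R,18E)-4-hydroxy-3-(methoxymethoxy)tricosa-1,18-dien-6-one
Conditions: PhI(O2CCF3)2, MeCN/H2O (9:1), 0 °C
Reagents that add atoms: water, O
Why: Oxidative dithiane hydrolysis with hypervalent iodine (Stork–Zhao) is fast at 0 °C and leaves the MOM ether, the free alcohol and both alkenes alone; the stereocentres are not touched.

**Step 8**
Reactants: 18 (3R,4R,18E)-4-hydroxy-3-(methoxymethoxy)tricosa-1,18-dien-6-one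
Product: 19 (3R,5R,6R)-3-[(E)-heptadec-12-en-1-yl]-6-(methoxymethoxy)octa-1,7-diene-3,5-diol
Conditions: CH2=CHMgBr (4 equiv), THF, −78 → −40 °C
Reagents that add atoms: vinylmagnesium bromide, C=C[Mg]Br
Why: Chelation-controlled (Cram–Reetz 1,3-) Grignard addition: the magnesium alkoxide of the β-hydroxyl holds the ketone in a six-membered chelate and vinyl attacks axially, trans to the C4 side chain, giving the 1,3-anti tertiary carbinol (1R in the target); expected dr about 4–8:1, with the epimeric diols separable on silica.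

**Step 9**
Reactants: 19 (3R,5R,6R)-3-[(E)-heptadec-12-en-1-yl]-6-(methoxymethoxy)octa-1,7-diene-3,5-diol
Product: 20 (1R,4R,5R)-1-[(E)-heptadec-12-en-1-yl]-4-(methoxymethoxy)cyclohex-2-ene-1,5-diol
Conditions: Grubbs II (5 mol %), CH2Cl2 (5 mM), 40 °C
Reagents that add atoms: none
Why: Ring-closing metathesis of the two terminal vinyl groups to a six-membered ring is much faster than any reaction of the remote internal chain alkene; it forms the only ring and the C2=C3 bond without touching a stereocentre.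

**Step 10**
Reactants: 20 (1R,4R,5R)-1-[(E)-heptadec-12-en-1-yl]-4-(methoxymethoxy)cyclohex-2-ene-1,5-diol
Product: 22 (1R,4R,5R)-1-[(E)-heptadec-12-en-1-yl]cyclohex-2-ene-1,4,5-triol, via bis-TMS bipyridinium acetal triflate 21 (not isolated)
Conditions: TMSOTf, 2,2′-bipyridyl, CH2Cl2, 0 °C → rt; then H2O
Reagents that add atoms: none
Why: Fujioka MOM cleavage: TMSOTf/2,2′-bipyridyl turns the MOM ether into a pyridinium N,O-acetal (the two hydroxyls are transiently TMS ethers) that water hydrolyses, so no protic acid meets the ionisable tertiary allylic alcohol, and no C–O bond at a stereocentre is broken.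

**Compound list**
1 | hex-1-yne | CCCCC#C | starting material
2 | (E)-hex-1-en-1-yl(diisobutyl)alane | CCCC/C=C/[Al](CC(C)C)CC(C)C | intermediate (not isolated)
3 | (E)-1-iodohex-1-ene | CCCC/C=C/I | intermediate
4 | 11-bromoundec-1-ene | C=CCCCCCCCCCBr | starting material
5 | 9-(11-bromoundecyl)-9-borabicyclo[3.3.1]nonane | BrCCCCCCCCCCCB1C2CCCC1CCC2 | intermediate (not isolated)
6 | (E)-1-bromoheptadec-12-ene | CCCC/C=C/CCCCCCCCCCCBr | intermediate
7 | 1,3-dithiane | C1CSCSC1 | starting material
8 | 2-bromo-1,1-dimethoxyethane | COC(CBr)OC | starting material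
9 | 2-lithio-1,3-dithiane | [Li]C1SCCCS1 | intermediate (not isolated)
10 | 2-(2,2-dimethoxyethyl)-1,3-dithiane | COC(OC)CC1SCCCS1 | intermediate
11 | 2-(2,2-dimethoxyethyl)-2-lithio-1,3-dithiane | COC(OC)CC1([Li])SCCCS1 | intermediate (not isolated)
12 | 2-(2,2-dimethoxyethyl)-2-[(E)-heptadec-12-en-1-yl]-1,3-dithiane | CCCC/C=C/CCCCCCCCCCCC1(CC(OC)OC)SCCCS1 | intermediate (not isolated)
13 | 2-{2-[(E)-heptadec-12-en-1-yl]-1,3-dithian-2-yl}acetaldehyde | CCCC/C=C/CCCCCCCCCCCC1(CC=O)SCCCS1 | intermediate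
14 | prop-2-en-1-ol | C=CCO | starting material
15 | 3-(methoxymethoxy)prop-1-ene | C=CCOCOC | intermediate
16 | [(Z)-3-(methoxymethoxy)prop-2-en-1-yl]bis(isopinocampheyl)borane, Ipc from (+)-α-pinene | COCO/C=C\CB([C@@H]1C[C@@H]2C[C@H]([C@H]1C)C2(C)C)[C@@H]1C[C@@H]2C[C@H]([C@H]1C)C2(C)C | intermediate (not isolated)
17 | (2R,3R)-1-{2-[(E)-heptadec-12-en-1-yl]-1,3-dithian-2-yl}-3-(methoxymethoxy)pent-4-en-2-ol | CCCC/C=C/CCCCCCCCCCCC1(C[C@@H](O)[C@H](OCOC)C=C)SCCCS1 | intermediate
18 | (3R,4R,18E)-4-hydroxy-3-(methoxymethoxy)tricosa-1,18-dien-6-one | CCCC/C=C/CCCCCCCCCCCC(=O)C[C@@H](O)[C@H](OCOC)C=C | intermediate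
19 | (3R,5R,6R)-3-[(E)-heptadec-12-en-1-yl]-6-(methoxymethoxy)octa-1,7-diene-3,5-diol | CCCC/C=C/CCCCCCCCCCC[C@](O)(C=C)C[C@@H](O)[C@H](OCOC)C=C | intermediate
20 | (1R,4R,5R)-1-[(E)-heptadec-12-en-1-yl]-4-(methoxymethoxy)cyclohex-2-ene-1,5-diol | CCCC/C=C/CCCCCCCCCCC[C@]1(O)C=C[C@@H](OCOC)[C@H](O)C1 | intermediate
21 | 1-(alkoxymethyl)-2,2′-bipyridin-1-ium triflate of 20 at O-4, with the 1- and 5-hydroxyls as TMS ethers | CCCC/C=C/CCCCCCCCCCC[C@]1(O[Si](C)(C)C)C=C[C@@H](OC[n+]2ccccc2-c2ccccn2)[C@H](O[Si](C)(C)C)C1.[O-]S(=O)(=O)C(F)(F)F | intermediate (not isolated)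
22 | (1R,4R,5R)-1-[(E)-heptadec-12-en-1-yl]cyclohex-2-ene-1,4,5-triol (CNP0317923.1) | CCCC/C=C/CCCCCCCCCCC[C@]1(O)C=C[C@@H](O)[C@H](O)C1 | target

**Totals**
Total step count: 10. Longest linear sequence: 8 (steps 1, 2, 4, 6, 7, 8, 9, 10, from hex-1-yne). The enantiomeric purity is fixed in step 6; if it falls short, 22 can be recrystallised.

**Three steps most likely to fail**

Step 8. C1 is set by 1,3-induction in an acyclic magnesium chelate, so the dr may be modest, and the magnesium aldolate can undergo retro-aldol cleavage. The fallback sets out from 18 and comes back at 19. Ethynylmagnesium bromide (THF, −78 °C), a slimmer nucleophile that follows the chelate more closely, is added to 18 to give (3R,5R,6R)-3-[(E)-heptadec-12-en-1-yl]-6-(methoxymethoxy)oct-7-en-1-yne-3,5-diol F1. After separation of any C3 epimer, Lindlar semi-hydrogenation (Pd/CaCO3/Pb, quinoline, H2 1 atm, EtOAc) reduces only the terminal alkyne and returns 19.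

Step 10. The MOM ether has to be cleaved beside a tertiary allylic alcohol that ionises easily. The fallback sets out from 17 and comes back at 22; it removes the MOM group before that alcohol exists and runs the end-game unprotected. HCl (cat.) in MeOH at 40 °C on the acid-proof dithiane 17 gives (2R,3R)-1-{2-[(E)-heptadec-12-en-1-yl]-1,3-dithian-2-yl}pent-4-ene-2,3-diol F2. PhI(O2CCF3)2 in aqueous MeCN then frees (3R,4R,18E)-3,4-dihydroxytricosa-1,18-dien-6-one F3, which sits in equilibrium with its five-membered hemiketal. Excess vinylmagnesium bromide (6 equiv) converts it to (3R,5R,6R)-3-[(E)-heptadec-12-en-1-yl]octa-1,7-diene-3,5,6-triol F4, and Grubbs II closes this triol directly to 22.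

Step 4. This alkylation builds a fully substituted dithiane carbon with an unactivated C17 bromide and is telescoped with the acetal hydrolysis. The fallback sets out from 7 and 6 and comes back at 13; it reverses the order of the two C1 bond formations and uses an epoxide as the second electrophile. 2-Lithio-1,3-dithiane (from 7, n-BuLi) is alkylated with 6 to give 2-[(E)-heptadec-12-en-1-yl]-1,3-dithiane F5. Lithiation with t-BuLi in THF/HMPA at −78 °C and opening of ethylene oxide gives 2-{2-[(E)-heptadec-12-en-1-yl]-1,3-dithian-2-yl}ethan-1-ol F6. Parikh–Doering oxidation (SO3·pyridine, DMSO, i-Pr2NEt), which spares the sulfur, returns 13.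

**Further compounds**
F1 | step 8 | (3R,5R,6R)-3-[(E)-heptadec-12-en-1-yl]-6-(methoxymethoxy)oct-7-en-1-yne-3,5-diol | CCCC/C=C/CCCCCCCCCCC[C@](O)(C#C)C[C@@H](O)[C@H](OCOC)C=C
F2 | step 10 | (2R,3R)-1-{2-[(E)-heptadec-12-en-1-yl]-1,3-dithian-2-yl}pent-4-ene-2,3-diol | CCCC/C=C/CCCCCCCCCCCC1(C[C@@H](O)[C@H](O)C=C)SCCCS1
F3 | step 10 | (3R,4R,18E)-3,4-dihydroxytricosa-1,18-dien-6-one | CCCC/C=C/CCCCCCCCCCCC(=O)C[C@@H](O)[C@H](O)C=C
F4 | step 10 | (3R,5R,6R)-3-[(E)-heptadec-12-en-1-yl]octa-1,7-diene-3,5,6-triol | CCCC/C=C/CCCCCCCCCCC[C@](O)(C=C)C[C@@H](O)[C@H](O)C=C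
F5 | step 4 | 2-[(E)-heptadec-12-en-1-yl]-1,3-dithiane | CCCC/C=C/CCCCCCCCCCCC1SCCCS1
F6 | step 4 | 2-{2-[(E)-heptadec-12-en-1-yl]-1,3-dithian-2-yl}ethan-1-ol | CCCC/C=C/CCCCCCCCCCCC1(CCO)SCCCS1
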